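Remark on the chemistry: the oxolane is numbered O1, C2–C5; Ca is the carbinol carbon on C3 and Cb the one on C4. CIP analysis of the target gives Ca = S, C3 = R, C4 = R, Cb = R. Every structure below was re-derived atom by atom on that basis and none needed correction. The 2S,3S centres of the succinyl compounds become 3R,4R in the oxolane only because the substituent ranking changes when C=O becomes CH2–O, not because the geometry changes.

## Structural features

The target is a 3,4-disubstituted oxolane (ring A) whose C3 and C4 each carry an aryl(hydroxy)methyl arm, both aryl groups being 4-hydroxy-3-methoxyphenyl (rings B and C). Four stereocentres stand in an unbroken row, Ca–C3–C4–Cb, with configuration S, R, R, R, and the two arms are trans on ring A. The constitution is twofold-symmetric but the configuration is not: the S,R,R,S isomer would have a C2 axis, and the target is its epimer at one carbinol. The fragile parts are the two para-hydroxybenzylic alcohols (quinone-methide formation with acid, base or heat, and hydrogenolysis) and the oxidisable free phenols. The real difficulty is to fix four contiguous centres absolutely and then break the symmetry at exactly one carbinol; the unstrained ring is not the problem. The key step uses the fact that C2–C3–C4–C5 is a succinic chain with C2 and C5 at the carboxyl level, so that Ca–C3 and Cb–C4 are both aldol bonds between a succinyl α-carbon and a vanillin-derived aldehyde carbon.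

## Logic of the disconnections

16 back to 15. No skeletal bond is cut; the two phenolic O–H bonds go back to O–CH2Ph ethers. The free para-hydroxybenzylic alcohols are the most sensitive feature, so they are released last under neutral conditions. The forward step must cleave O–CH2Ph without touching the benzylic C–OH bonds.

15 back to 14 and 13. The C–H bond at Cb is cut (a reduction), and the resulting ketone 14 is taken back to the S carbinol of 13 (an oxidation). The reason is that 13 has a C2 axis, so its two carbinols are homotopic and inversion of either one gives 15. The gain is that the unsymmetrical target reduces to a symmetric compound that one auxiliary-controlled reaction can deliver. The forward steps must stop at mono-oxidation, avoid epimerising the ring carbon next to the new ketone, and reduce under reagent control to R.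

13 back to 12, 11 and 10. After re-capping the carbinols as silyl ethers (12), the O1–C5 bond of ring A is cut (equivalent to O1–C2 by symmetry), giving a 1,4-diol 10 by way of its monosulfonate 11. A 5-exo-tet etherification at a primary carbon is reliable and touches no stereocentre. The forward step must sulfonylate once only, and the secondary carbinols must stay capped, because each could otherwise close a competing five-membered ring onto the same CH2.

10 back to 9 and 8. C2 and C5 are raised to the carboxyl level as N-acyl oxazolidinones, which cuts the two N–C(acyl) bonds in the reductive sense. This reveals the succinyl bis(imide) skeleton and puts a stereocontrolling group at each end. The forward steps must deliver hydride to two hindered exocyclic carbonyls, and the hydroxyls of 8 must be silylated before they can lactonise onto the opposite imide.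

8 back to 4 and two molecules of 5 (through 6 and 7). Ca–C3 and Cb–C4 are cut together. Both are aldol bonds of one symmetric bis(enolate), so two skeletal bonds and all four stereocentres come from one operation on a four-carbon core. The forward step must form two adjacent boron enolates and achieve syn selectivity and the same enolate face twice.

4 back to 1 and 2 (through 3). The two N–acyl bonds are cut, leading to a commercial diacid chloride and a commercial auxiliary. The forward step only needs clean double N-acylation.

## Other disconnections considered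

Alternative 1: The cut runs through C2–C3 and C4–C5, so ring A splits into a C–O–C unit and the C3–C4 unit.
- Forward key step: fluoride (CsF) desilylates chloromethyl (trimethylsilyl)methyl ether A2 with loss of chloride. The parent carbonyl ylide so formed adds by a concerted suprafacial [3+2] cycloaddition to the E alkene of fumaric bis[(2S,5S)-2,5-dimethylpyrrolidide] A1, giving trans-oxolane-3,4-dicarboxylic bis[(2S,5S)-2,5-dimethylpyrrolidide] A3.
- In its favour: ring A and the trans C3/C4 relationship arise in one step, the trans geometry follows stereospecifically from the alkene, and no hydroxyl is present that could lactonise. On these points it is better than the chosen plan, which needs a separate ring closure and a silyl on/off pair.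
- Against it here: the ylide is a small, very reactive dipole, so face differentiation by the pyrrolidine methyl groups is uncertain. The two hindered tertiary amides of A3 must be converted into aryl ketones, for instance (3R,4R)-3,4-bis[4-(benzyloxy)-3-methoxybenzoyl]oxolane A4, and such amides are poor partners for aryl organometallics. From A4 both carbinol centres rest on late reagent control with opposite catalyst antipodes, again through mono-reduction of two homotopic ketones.
- Comparison: structurally it solves the ring and two centres, whereas the chosen plan solves all four chain centres. Mechanistically both use a chiral amide-type controller, but in the chosen plan it sits inside a closed chair transition state and here it acts at a distance on an early transition state. The statistical desymmetrisation is equal in both. In step count the alternative (about seven steps) is better than the chosen plan (nine), provided facial selectivity and the amide-to-ketone conversion hold.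

Alternative 2: The cut removes the Ca–O and Cb–O bonds and returns C3 and C4 to sp2 carbons.
- Forward key step: sensitised photooxygenation (O2, 5,10,15,20-tetraphenylporphyrin, light) of (3Z,4Z)-3,4-bis[4-(benzyloxy)-3-methoxybenzylidene]oxolane A5, whose diene is held s-cis by ring A. Suprafacial [4+2] addition gives the meso endoperoxide A6 (cis-1,4-diaryl-1,4,5,7-tetrahydrofuro[3,4-d][1,2]dioxine), and O–O reduction would give the meso diol A7.
- In its favour: the two carbinols emerge with opposite descriptors, which is the relationship in the target, so no carbinol has to be inverted. On this point, and in the number of steps to the oxygenated skeleton, it is better than the chosen plan.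
- Against it here: A6 and A7 are achiral, so absolute configuration still has to be introduced by a desymmetrising step. C3 and C4 are an alkene that must become trans centres, whereas hydrogen adds syn and would give the cis ring. The benzylic hydrogens next to the peroxide invite base-induced Kornblum–DeLaMare fragmentation, and electron-rich styrene units can also react with singlet oxygen by [2+2] addition and cleavage.
- Comparison: structurally it fixes only the relative configuration of Ca and Cb, whereas the chosen plan fixes all four centres absolutely and corrects one. Mechanistically it is pericyclic with no external stereocontrol, against auxiliary control. It is shorter up to A7, but the trans ring and the enantiocontrol have no short reliable answer, so the total is not expected to be lower.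

Alternative 3: The cut is the C2–C3 bond, with Ca taken back to an aldehyde and Cb to the carbon of a 1-arylvinyl group.
- Forward key step: Me3SiOTf opens the acetal of (5S)-5-{1-[4-(benzyloxy)-3-methoxyphenyl]ethenyl}-4,5-dihydro-1,3-dioxepine A8 at the enol oxygen. The freed enol carbon attacks the tethered oxocarbenium carbon in a five-membered ring closure (a ring contraction of the Petasis–Ferrier kind), giving (3R,4S)-4-{1-[4-(benzyloxy)-3-methoxyphenyl]ethenyl}oxolane-3-carbaldehyde A9.
- In its favour: the two arms differ chemically from the start (aldehyde and styrene), so no statistical step is needed, which is better than the chosen plan. The trans ring relationship is thermodynamically correctable at the enolisable aldehyde, and no lactonisation can intervene.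
- Against it here: the key step makes only one skeletal bond and one stereocentre. A8 must first be made as a single enantiomer. Ca then needs an aryl-metal addition to an α-branched aldehyde with uncertain 1,2-induction, and Cb needs oxidative cleavage of the alkene beside electron-rich arenes followed by a reagent-controlled reduction. The Lewis acid also meets an electron-rich styrene that can act as a competing π-nucleophile.
- Comparison: structurally it gives one bond and one centre against two bonds and four centres. Mechanistically it is a cationic, substrate-controlled rearrangement against closed-transition-state auxiliary control. In step economy it is clearly longer (well over ten steps) than the chosen plan.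

Key step: step 2

## Route

Step 1
Reactants: 1 (S)-4-benzyl-2-oxazolidinone; 2 succinyl chloride
Product: 4 succinyl bis[(S)-4-benzyl-2-oxazolidinone] [(4S,4'S)-3,3'-butanedioylbis(4-benzyl-1,3-oxazolidin-2-one)], via lithium (S)-4-benzyl-2-oxooxazolidin-3-ide 3 (not isolated)
Conditions: 1 (2.1 equiv), n-BuLi (2.1 equiv), THF, −78 °C; then 2 (1.0 equiv), −78 → 0 °C; aq. NH4Cl
Reagents that add atoms: none
Why: N-acylation of a lithiated oxazolidinone by an acid chloride (standard imide formation); both acyl chloride ends are equivalent and the auxiliary stereocentres are not touched.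

Step 2
Reactants: 4 succinyl bis[(S)-4-benzyl-2-oxazolidinone]; 5 4-benzyloxy-3-methoxybenzaldehyde (O-benzylvanillin)
Product: 8 syn,syn double aldol bis(imide) [(4S,4'S)-3,3'-{(2S,3S)-2,3-bis{(S)-[4-(benzyloxy)-3-methoxyphenyl](hydroxy)methyl}butanedioyl}bis(4-benzyl-1,3-oxazolidin-2-one)], via (Z,Z)-bis(dibutylboron enolate) 6 (not isolated), via bis(dibutylboron aldolate) 7 (not isolated)
Conditions: Bu2BOTf (2.4 equiv), iPr2NEt (2.8 equiv), CH2Cl2, −78 → 0 °C; 5 (2.6 equiv), −78 → −20 °C; KH2PO4/Na2HPO4 buffer (pH 7), MeOH, 30% H2O2, 0 °C
Reagents that add atoms: none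
Why: Proposed new method: soft enolisation of both imides by Bu2BOTf/iPr2NEt should give the (Z,Z)-bis(boron enolate) 6, a 1,4-dioxygenated diene in which no electrophilic imide carbonyl remains, so the aldolate of the first addition cannot lactonise before the second C–C bond is made; each enolate then adds to 5 through a closed six-membered Zimmerman–Traxler chair with boron bridging the two oxygens. The closest known reaction type is the Evans syn aldol of succinate half-ester imides, and for the two-directional aspect the Lewis-acid double aldol of 2,5-bis(silyloxy)furans with aryl aldehydes; the double addition on a bis(imide) is not established. No ring is closed, so no mode of closure has to be judged. C3 and C4 are set by the auxiliaries: with the oxazolidinone carbonyl opposed to the enolate C–O dipole, the 4-benzyl group covers one enolate face and the aldehyde enters from the other, which for the S auxiliary gives the 2S,3S succinyl centres (3R,4R in the oxolane). Ca and Cb follow from the Z enolate geometry and the equatorial aryl group in the chair, which enforce the syn relationship and hence the S carbinols. The step needs syn selectivity twice and the same enolate face twice; in the second addition the auxiliary must override the new neighbouring stereocentre and the bulk of the first aldolate, which is plausible because β-branched N-acyl oxazolidinones are known to react under auxiliary control. Excess Bu2BOTf, complete enolisation before any aldehyde is added, temperatures not above −20 °C and a cold buffered oxidative work-up are planned so that the γ-hydroxy imides do not lactonise, and crude 8 goes straight into step 3.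

Step 3
Reactants: 8 syn,syn double aldol bis(imide)
Product: 9 bis(tert-butyldimethylsilyl) ether of 8 [(4S,4'S)-3,3'-{(2S,3S)-2,3-bis{(S)-[4-(benzyloxy)-3-methoxyphenyl][(tert-butyldimethylsilyl)oxy]methyl}butanedioyl}bis(4-benzyl-1,3-oxazolidin-2-one)]
Conditions: TBSOTf (3 equiv), 2,6-lutidine (5 equiv), CH2Cl2, −78 → 0 °C (crude 8 used at once)
Reagents that add atoms: tert-butyldimethylsilyl trifluoromethanesulfonate (TBSOTf), CC(C)(C)[Si](C)(C)OS(=O)(=O)C(F)(F)F
Why: O-silylation of secondary alcohols with a silyl triflate and a hindered pyridine base; it removes the only nucleophiles that could lactonise onto the imides or later compete in the ring closure, and no stereocentre is involved.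

Step 4
Reactants: 9 bis(silyl ether) bis(imide)
Product: 10 (2R,3R)-2,3-bis{(S)-[4-(benzyloxy)-3-methoxyphenyl][(tert-butyldimethylsilyl)oxy]methyl}butane-1,4-diol
Conditions: LiBH4 (6 equiv), MeOH (6 equiv), THF, 0 °C → rt; then H2O
Reagents that add atoms: none
Why: Reductive cleavage of N-acyl oxazolidinones by LiBH4 (hydride attack at the exocyclic carbonyl, auxiliary 1 released and recoverable); a γ-lactone formed after the first reduction would be reduced on to the same diol, and the α-centres are not enolised under these conditions.

Step 5
Reactants: 10 bis(silyloxy) 1,4-diol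
Product: 12 (3R,4R)-3,4-bis{(S)-[4-(benzyloxy)-3-methoxyphenyl][(tert-butyldimethylsilyl)oxy]methyl}oxolane, via monotosylate 11 (not isolated)
Conditions: TsCl (1.1 equiv), pyridine, 4-(dimethylamino)pyridine (cat.), 0 °C → 50 °C
Reagents that add atoms: none
Why: Monosulfonylation of a 1,4-diol followed by intramolecular Williamson etherification (5-exo-tet attack of the remaining primary hydroxyl on the primary tosylate); the two primary hydroxyls are homotopic so either monotosylate gives the same oxolane, substitution occurs at CH2 and leaves all four stereocentres untouched, and the absence of alkoxide avoids silyl migration.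

Step 6
Reactants: 12 bis(silyl ether) oxolane
Product: 13 (S,S)-[(3R,4R)-oxolane-3,4-diyl]bis{[4-(benzyloxy)-3-methoxyphenyl]methanol}
Conditions: Bu4NF (3 equiv), THF, 0 °C → rt
Reagents that add atoms: none
Why: Fluoride cleavage of alkyl silyl ethers; the aryl benzyl ethers and the oxolane are inert and no C–O bond at a carbinol is broken, so both S configurations are kept.

Step 7
Reactants: 13 twofold-symmetric diol
Product: 14 [4-(benzyloxy)-3-methoxyphenyl]{(3R,4R)-4-{(S)-[4-(benzyloxy)-3-methoxyphenyl](hydroxy)methyl}oxolan-3-yl}methanone
Conditions: activated MnO2 (added in portions), CH2Cl2, rt; stopped at partial conversion, unchanged 13 recycled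
Reagents that add atoms: none
Why: Selective oxidation of a benzylic alcohol by MnO2 under neutral heterogeneous conditions; the two carbinols are homotopic, so only the degree of oxidation has to be controlled (statistical, with recovery of 13), and the neutral medium should not enolise the new aryl ketone, so C4 stays trans.

Step 8
Reactants: 14 keto alcohol
Product: 15 (S)-[4-(benzyloxy)-3-methoxyphenyl]{(3R,4R)-4-{(R)-[4-(benzyloxy)-3-methoxyphenyl](hydroxy)methyl}oxolan-3-yl}methanol
Conditions: (3aS)-1-methyl-3,3-diphenyltetrahydro-1H,3H-pyrrolo[1,2-c][1,3,2]oxazaborole (0.3 equiv), BH3·SMe2 (2.5 equiv), THF, −30 °C; MeOH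
Reagents that add atoms: none
Why: Corey–Bakshi–Shibata reduction of an aryl alkyl ketone; with the aryl group as the large substituent the S catalyst should deliver hydride to the face that gives the R carbinol (the sense of acetophenone to (R)-1-phenylethanol), and the only other possible product is 13, which can re-enter step 7.

Step 9
Reactants: 15 S,R diol bis(benzyl ether)
Product: 16 4-[(S)-hydroxy{(3R,4R)-4-[(R)-hydroxy(4-hydroxy-3-methoxyphenyl)methyl]oxolan-3-yl}methyl]-2-methoxyphenol (target)
Conditions: H2 (1 atm), 10% Pd/C, EtOAc/EtOH, rt; stopped as soon as 15 is consumed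
Reagents that add atoms: none
Why: Hydrogenolysis of aryl benzyl ethers over Pd/C under neutral conditions, which is much faster than hydrogenolysis of a secondary benzylic C–OH bond in the absence of acid; no stereocentre is touched.

## Compound list

1 | (S)-4-benzyl-2-oxazolidinone | O=C1OC[C@H](Cc2ccccc2)N1 | starting material
2 | succinyl chloride | O=C(Cl)CCC(=O)Cl | starting material
3 | lithium (S)-4-benzyl-2-oxooxazolidin-3-ide | [Li+].O=C1OC[C@H](Cc2ccccc2)[N-]1 | intermediate
4 | succinyl bis[(S)-4-benzyl-2-oxazolidinone] | O=C1OC[C@H](Cc2ccccc2)N1C(=O)CCC(=O)N1[C@@H](Cc2ccccc2)COC1=O | intermediate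
5 | 4-benzyloxy-3-methoxybenzaldehyde | COc1cc(C=O)ccc1OCc1ccccc1 | starting material
6 | (Z,Z)-bis(dibutylboron enolate) of 4 | CCCCB(CCCC)O/C(=C\C=C(/OB(CCCC)CCCC)N1[C@@H](Cc2ccccc2)COC1=O)N1[C@@H](Cc2ccccc2)COC1=O | intermediate
7 | bis(dibutylboron aldolate) of 8 | COc1cc([C@@H](OB(CCCC)CCCC)[C@@H](C(=O)N2[C@@H](Cc3ccccc3)COC2=O)[C@H](C(=O)N2[C@@H](Cc3ccccc3)COC2=O)[C@H](OB(CCCC)CCCC)c2ccc(OCc3ccccc3)c(OC)c2)ccc1OCc1ccccc1 | intermediate
8 | (4S,4'S)-3,3'-{(2S,3S)-2,3-bis{(S)-[4-(benzyloxy)-3-methoxyphenyl](hydroxy)methyl}butanedioyl}bis(4-benzyl-1,3-oxazolidin-2-one) | COc1cc([C@@H](O)[C@@H](C(=O)N2[C@@H](Cc3ccccc3)COC2=O)[C@H](C(=O)N2[C@@H](Cc3ccccc3)COC2=O)[C@H](O)c2ccc(OCc3ccccc3)c(OC)c2)ccc1OCc1ccccc1 | intermediate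
9 | bis(tert-butyldimethylsilyl) ether of 8 | COc1cc([C@@H](O[Si](C)(C)C(C)(C)C)[C@@H](C(=O)N2[C@@H](Cc3ccccc3)COC2=O)[C@H](C(=O)N2[C@@H](Cc3ccccc3)COC2=O)[C@H](O[Si](C)(C)C(C)(C)C)c2ccc(OCc3ccccc3)c(OC)c2)ccc1OCc1ccccc1 | intermediate
10 | (2R,3R)-2,3-bis{(S)-[4-(benzyloxy)-3-methoxyphenyl][(tert-butyldimethylsilyl)oxy]methyl}butane-1,4-diol | COc1cc([C@@H](O[Si](C)(C)C(C)(C)C)[C@@H](CO)[C@H](CO)[C@H](O[Si](C)(C)C(C)(C)C)c2ccc(OCc3ccccc3)c(OC)c2)ccc1OCc1ccccc1 | intermediate
11 | (2R,3R)-2,3-bis{(S)-[4-(benzyloxy)-3-methoxyphenyl][(tert-butyldimethylsilyl)oxy]methyl}-4-hydroxybutyl 4-methylbenzenesulfonate | COc1cc([C@@H](O[Si](C)(C)C(C)(C)C)[C@@H](COS(=O)(=O)c2ccc(C)cc2)[C@H](CO)[C@H](O[Si](C)(C)C(C)(C)C)c2ccc(OCc3ccccc3)c(OC)c2)ccc1OCc1ccccc1 | intermediate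
12 | (3R,4R)-3,4-bis{(S)-[4-(benzyloxy)-3-methoxyphenyl][(tert-butyldimethylsilyl)oxy]methyl}oxolane | COc1cc([C@@H](O[Si](C)(C)C(C)(C)C)[C@H]2COC[C@@H]2[C@H](O[Si](C)(C)C(C)(C)C)c2ccc(OCc3ccccc3)c(OC)c2)ccc1OCc1ccccc1 | intermediate
13 | (S,S)-[(3R,4R)-oxolane-3,4-diyl]bis{[4-(benzyloxy)-3-methoxyphenyl]methanol} | COc1cc([C@@H](O)[C@H]2COC[C@@H]2[C@H](O)c2ccc(OCc3ccccc3)c(OC)c2)ccc1OCc1ccccc1 | intermediate
14 | [4-(benzyloxy)-3-methoxyphenyl]{(3R,4R)-4-{(S)-[4-(benzyloxy)-3-methoxyphenyl](hydroxy)methyl}oxolan-3-yl}methanone | COc1cc([C@@H](O)[C@H]2COC[C@@H]2C(=O)c2ccc(OCc3ccccc3)c(OC)c2)ccc1OCc1ccccc1 | intermediate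
15 | (S)-[4-(benzyloxy)-3-methoxyphenyl]{(3R,4R)-4-{(R)-[4-(benzyloxy)-3-methoxyphenyl](hydroxy)methyl}oxolan-3-yl}methanol | COc1cc([C@@H](O)[C@H]2COC[C@@H]2[C@@H](O)c2ccc(OCc3ccccc3)c(OC)c2)ccc1OCc1ccccc1 | intermediate
16 | 4-[(S)-hydroxy{(3R,4R)-4-[(R)-hydroxy(4-hydroxy-3-methoxyphenyl)methyl]oxolan-3-yl}methyl]-2-methoxyphenol | COc1cc([C@@H](O)[C@H]2COC[C@@H]2[C@@H](O)c2ccc(O)c(OC)c2)ccc1O | target

## Step count and least certain steps

Total: 9 steps. Longest linear sequence: 9 steps (from 1 and 2 to 16; 5 enters in step 2).

Step 2 (key step, the proposed new method).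
- What may go wrong: the second enolisation may be incomplete, so that a mono-enolate reacts and its boron aldolate acylates itself on the remaining imide (lactonisation with loss of an auxiliary). Facial selectivity may erode in the second addition next to the first aldolate. Both hydroxyls of the product may lactonise onto the opposite imides during work-up or chromatography, since the cis-fused bis(lactone) is geometrically within reach.
- Fallback (known chemistry, one aldol at a time, never with a free aldolate beside an unhindered imide): it sets out from 1 and returns at 9. Compound 1 is acylated with the mixed pivalic anhydride of 4-tert-butoxy-4-oxobutanoic acid (PivCl, Et3N; then 1, LiCl) to give tert-butyl 4-[(4S)-4-benzyl-2-oxo-1,3-oxazolidin-3-yl]-4-oxobutanoate F1. A single Evans syn aldol of F1 with 5 (Bu2BOTf, iPr2NEt) is the established reaction of succinate half-ester imides, and the bulky tert-butyl ester is a poor acyl acceptor; it should give tert-butyl (3S,4S)-3-{[(4S)-4-benzyl-2-oxo-1,3-oxazolidin-3-yl]carbonyl}-4-[4-(benzyloxy)-3-methoxyphenyl]-4-hydroxybutanoate F2. This is silylated (TBSOTf, 2,6-lutidine) to its tert-butyldimethylsilyl ether F3. The tert-butyl ester is cleaved with Me3SiOTf/2,6-lutidine and aqueous work-up to the carboxylic acid F4, which is coupled with lithiated 1 through its pivalic mixed anhydride to the monoadduct bis(imide) F5. A second Evans syn aldol with 5 at the remaining CH2–C(=O) imide gives the mono-silylated double adduct F6, and silylation of its free hydroxyl gives 9.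

Step 4.
- What may go wrong: hydride attack at the ring carbonyl of the auxiliary (endocyclic cleavage), because both exocyclic carbonyls are flanked by α-branching and silyloxy groups; or the reduction may stall at the lactone stage.
- Fallback: it sets out from 9 and returns at 10. LiOH/H2O2 (THF/H2O, 0 °C) cleaves both auxiliaries at the exocyclic carbonyl to (2S,3S)-2,3-bis{(S)-[4-(benzyloxy)-3-methoxyphenyl][(tert-butyldimethylsilyl)oxy]methyl}butanedioic acid F7, and BH3·SMe2 (THF, 0 °C → rt) reduces the diacid to 10.

Step 7.
- What may go wrong: over-oxidation of the second carbinol and the statistical ceiling on mono-oxidation; surface- or base-induced epimerisation at C4 of the hydroxy ketone, driven by closure of a cis-fused hemiketal.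
- Fallback: it sets out from 12 and returns at 15. One silyl ether is removed (Bu4NF, 1 equiv, buffered with AcOH; 12 and 13 recycled) to give the mono-alcohol F8. Dess–Martin periodinane gives the ketone F9, in which the second carbinol is still capped, so neither over-oxidation nor hemiketal formation is possible. The oxazaborolidine reduction of step 8 then gives the R alcohol F10, and Bu4NF gives 15.

Step 8.
- What may go wrong: poor facial selectivity, because the alkyl side of the ketone is α-branched and the free hydroxyl, once converted into an alkoxyborane, may deliver hydride intramolecularly without catalyst control.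
- Fallback: it sets out from 13 and returns at 15. A Mitsunobu reaction with one equivalent of 4-nitrobenzoic acid (PPh3, DIAD, toluene, −20 °C) inverts one of the homotopic carbinols and gives the mono(4-nitrobenzoate) F11; K2CO3/MeOH removes the ester to give 15.

Step 9.
- What may go wrong: over-reduction with loss of a benzylic hydroxyl, or quinone-methide chemistry of the released para-hydroxybenzylic alcohols if traces of acid sit on the catalyst.
- Fallback: it sets out from 15 and returns at 16. Both carbinols are capped (Et3SiCl, imidazole) to the bis(triethylsilyl) ether F12. The benzyl ethers are hydrogenolysed (H2, Pd/C, EtOAc) to the bis(phenol) F13, whose benzylic C–O bonds are shielded by silicon. Bu4NF buffered with AcOH at 0 °C then releases 16.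

## Further compounds

F1 | step 2 | tert-butyl 4-[(4S)-4-benzyl-2-oxo-1,3-oxazolidin-3-yl]-4-oxobutanoate | CC(C)(C)OC(=O)CCC(=O)N1[C@@H](Cc2ccccc2)COC1=O
F2 | step 2 | tert-butyl (3S,4S)-3-{[(4S)-4-benzyl-2-oxo-1,3-oxazolidin-3-yl]carbonyl}-4-[4-(benzyloxy)-3-methoxyphenyl]-4-hydroxybutanoate | COc1cc([C@@H](O)[C@H](CC(=O)OC(C)(C)C)C(=O)N2[C@@H](Cc3ccccc3)COC2=O)ccc1OCc1ccccc1
F3 | step 2 | tert-butyl (3S,4S)-3-{[(4S)-4-benzyl-2-oxo-1,3-oxazolidin-3-yl]carbonyl}-4-[4-(benzyloxy)-3-methoxyphenyl]-4-[(tert-butyldimethylsilyl)oxy]butanoate | COc1cc([C@@H](O[Si](C)(C)C(C)(C)C)[C@H](CC(=O)OC(C)(C)C)C(=O)N2[C@@H](Cc3ccccc3)COC2=O)ccc1OCc1ccccc1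
F4 | step 2 | (3S,4S)-3-{[(4S)-4-benzyl-2-oxo-1,3-oxazolidin-3-yl]carbonyl}-4-[4-(benzyloxy)-3-methoxyphenyl]-4-[(tert-butyldimethylsilyl)oxy]butanoic acid | COc1cc([C@@H](O[Si](C)(C)C(C)(C)C)[C@H](CC(=O)O)C(=O)N2[C@@H](Cc3ccccc3)COC2=O)ccc1OCc1ccccc1
F5 | step 2 | (4S,4'S)-3,3'-{(2S)-2-{(S)-[4-(benzyloxy)-3-methoxyphenyl][(tert-butyldimethylsilyl)oxy]methyl}butanedioyl}bis(4-benzyl-1,3-oxazolidin-2-one) | COc1cc([C@@H](O[Si](C)(C)C(C)(C)C)[C@H](CC(=O)N2[C@@H](Cc3ccccc3)COC2=O)C(=O)N2[C@@H](Cc3ccccc3)COC2=O)ccc1OCc1ccccc1
F6 | step 2 | (4S,4'S)-3,3'-{(2S,3S)-2-{(S)-[4-(benzyloxy)-3-methoxyphenyl][(tert-butyldimethylsilyl)oxy]methyl}-3-{(S)-[4-(benzyloxy)-3-methoxyphenyl](hydroxy)methyl}butanedioyl}bis(4-benzyl-1,3-oxazolidin-2-one) | COc1cc([C@@H](O[Si](C)(C)C(C)(C)C)[C@@H](C(=O)N2[C@@H](Cc3ccccc3)COC2=O)[C@H](C(=O)N2[C@@H](Cc3ccccc3)COC2=O)[C@H](O)c2ccc(OCc3ccccc3)c(OC)c2)ccc1OCc1ccccc1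
F7 | step 4 | (2S,3S)-2,3-bis{(S)-[4-(benzyloxy)-3-methoxyphenyl][(tert-butyldimethylsilyl)oxy]methyl}butanedioic acid | COc1cc([C@@H](O[Si](C)(C)C(C)(C)C)[C@@H](C(=O)O)[C@H](C(=O)O)[C@H](O[Si](C)(C)C(C)(C)C)c2ccc(OCc3ccccc3)c(OC)c2)ccc1OCc1ccccc1
F8 | step 7 | (S)-[4-(benzyloxy)-3-methoxyphenyl]{(3R,4R)-4-{(S)-[4-(benzyloxy)-3-methoxyphenyl][(tert-butyldimethylsilyl)oxy]methyl}oxolan-3-yl}methanol | COc1cc([C@@H](O[Si](C)(C)C(C)(C)C)[C@H]2COC[C@@H]2[C@H](O)c2ccc(OCc3ccccc3)c(OC)c2)ccc1OCc1ccccc1
F9 | step 7 | [4-(benzyloxy)-3-methoxyphenyl]{(3R,4R)-4-{(S)-[4-(benzyloxy)-3-methoxyphenyl][(tert-butyldimethylsilyl)oxy]methyl}oxolan-3-yl}methanone | COc1cc([C@@H](O[Si](C)(C)C(C)(C)C)[C@H]2COC[C@@H]2C(=O)c2ccc(OCc3ccccc3)c(OC)c2)ccc1OCc1ccccc1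
F10 | step 7 | (R)-[4-(benzyloxy)-3-methoxyphenyl]{(3R,4R)-4-{(S)-[4-(benzyloxy)-3-methoxyphenyl][(tert-butyldimethylsilyl)oxy]methyl}oxolan-3-yl}methanol | COc1cc([C@@H](O[Si](C)(C)C(C)(C)C)[C@H]2COC[C@@H]2[C@@H](O)c2ccc(OCc3ccccc3)c(OC)c2)ccc1OCc1ccccc1
F11 | step 8 | (R)-[4-(benzyloxy)-3-methoxyphenyl]{(3R,4R)-4-{(S)-[4-(benzyloxy)-3-methoxyphenyl](hydroxy)methyl}oxolan-3-yl}methyl 4-nitrobenzoate | COc1cc([C@@H](O)[C@H]2COC[C@@H]2[C@@H](OC(=O)c2ccc(cc2)[N+](=O)[O-])c2ccc(OCc3ccccc3)c(OC)c2)ccc1OCc1ccccc1
F12 | step 9 | bis(triethylsilyl) ether of 15 | COc1cc([C@@H](O[Si](CC)(CC)CC)[C@H]2COC[C@@H]2[C@@H](O[Si](CC)(CC)CC)c2ccc(OCc3ccccc3)c(OC)c2)ccc1OCc1ccccc1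
F13 | step 9 | bis(triethylsilyl) ether of 16 at the two carbinol oxygens | COc1cc([C@@H](O[Si](CC)(CC)CC)[C@H]2COC[C@@H]2[C@@H](O[Si](CC)(CC)CC)c2ccc(O)c(OC)c2)ccc1O
A1 | alternative 1 | fumaric bis[(2S,5S)-2,5-dimethylpyrrolidide] | C[C@H]1CC[C@H](C)N1C(=O)/C=C/C(=O)N1[C@@H](C)CC[C@@H]1C
A2 | alternative 1 | chloromethyl (trimethylsilyl)methyl ether | C[Si](C)(C)COCCl
A3 | alternative 1 | (3R,4R)-oxolane-3,4-dicarboxylic bis[(2S,5S)-2,5-dimethylpyrrolidide] | C[C@H]1CC[C@H](C)N1C(=O)[C@H]1COC[C@@H]1C(=O)N1[C@@H](C)CC[C@@H]1C
A4 | alternative 1 | (3R,4R)-3,4-bis[4-(benzyloxy)-3-methoxybenzoyl]oxolane | COc1cc(C(=O)[C@H]2COC[C@@H]2C(=O)c2ccc(OCc3ccccc3)c(OC)c2)ccc1OCc1ccccc1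
A5 | alternative 2 | (3Z,4Z)-3,4-bis[4-(benzyloxy)-3-methoxybenzylidene]oxolane | COc1cc(/C=C2\COC/C2=C\c2ccc(OCc3ccccc3)c(OC)c2)ccc1OCc1ccccc1
A6 | alternative 2 | meso (1R,4S)-1,4-bis[4-(benzyloxy)-3-methoxyphenyl]-1,4,5,7-tetrahydrofuro[3,4-d][1,2]dioxine | COc1cc([C@H]2OO[C@@H](c3ccc(OCc4ccccc4)c(OC)c3)C3=C2COC3)ccc1OCc1ccccc1
A7 | alternative 2 | meso (R,S)-(2,5-dihydrofuran-3,4-diyl)bis{[4-(benzyloxy)-3-methoxyphenyl]methanol} | COc1cc([C@@H](O)C2=C(COC2)[C@@H](O)c2ccc(OCc3ccccc3)c(OC)c2)ccc1OCc1ccccc1
A8 | alternative 3 | (5S)-5-{1-[4-(benzyloxy)-3-methoxyphenyl]ethenyl}-4,5-dihydro-1,3-dioxepine | C=C(c1ccc(OCc2ccccc2)c(OC)c1)[C@H]1COCOC=C1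
A9 | alternative 3 | (3R,4S)-4-{1-[4-(benzyloxy)-3-methoxyphenyl]ethenyl}oxolane-3-carbaldehyde | O=C[C@H]1COC[C@@H]1C(=C)c1ccc(OCc2ccccc2)c(OC)c1
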